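**Retrosynthetic overview**
1. The target is the mono-ketal of commercial all-trans-canthaxanthin with a C34 syn-diol. The spiro dioxolane is cut first (Noyori ketalisation); it is the only ring made in the route and it is made last, the carotenoid rings and polyene being bought intact.
2. Diol: the C9–C10 bond comes from Cram-chelate addition of a C13 Grignard reagent (left fragment, C1–C9) to an α-benzyloxy methyl ketone (C10–C24); this sets C10 from C11.
3. Ketone: the C13–C14 bond comes from Negishi coupling of a zinc reagent made from (R)-α-hydroxy-γ-butyrolactone (C10–C13, source of C11) with an (E)-vinyl iodide obtained by zirconium-catalysed carboalumination of the right-fragment alkyne (C14–C24).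
4. Both C13 fragments: two rounds of "alkyllithium opens α-methyl-γ-butyrolactone, then Wittig methylenation". The four methyl-bearing centres are bought with the lactone (R and R on the left; S outer and R inner on the right).

Assumption: both enantiomers of α-methyl-γ-butyrolactone, (R)-α-hydroxy-γ-butyrolactone and all-trans-canthaxanthin are taken as commercial; the target centres read from the SMILES are 3R,7R,10R,11R,18R,22S (squalene numbering) and R at the spiro carbon (carotenoid C-4').

**Left fragment (C1–C9)**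

Step 1
Reactants: 1 (3R)-3-methyloxolan-2-one [(R)-α-methyl-γ-butyrolactone]
Product: 2 (3R)-5-hydroxy-3-methylpentan-2-one
Conditions: MeLi (1.05 equiv), Et2O, −78 °C; AcOH quench at −78 °C
Reagents that add atoms: methyllithium, [Li]C
Why: Acyl addition of an alkyllithium to a γ-lactone stops at the lithium lactolate at −78 °C, so one methyl is delivered and the hydroxy ketone is freed only on quench; the α-methyl centre comes unchanged from 1.

Step 2
Reactants: 2 (3R)-5-hydroxy-3-methylpentan-2-one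
Product: 3 (3R)-3,4-dimethylpent-4-en-1-ol
Conditions: Ph3PCH3Br (2.5 equiv), KN(SiMe3)2 (2.4 equiv), THF, 0 °C → rt
Reagents that add atoms: methyltriphenylphosphonium bromide, C[P+](c1ccccc1)(c1ccccc1)c1ccccc1.[Br-]
Why: Wittig methylenation of the open-chain ketone (free hydroxyl carried as alkoxide); the ylide adds to the carbonyl faster than it enolises toward the hindered α-CH, so the stereocentre is kept.

Step 3
Reactants: 3 (3R)-3,4-dimethylpent-4-en-1-ol
Product: 4 (3R)-5-iodo-2,3-dimethylpent-1-ene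
Conditions: I2, PPh3, imidazole, CH2Cl2, 0 °C
Reagents that add atoms: iodine, [I][I]
Why: Appel-type iodination, SN2 of iodide on the primary alkoxyphosphonium ion; alkene and stereocentre are not involved.

Step 4
Reactants: 4 (3R)-5-iodo-2,3-dimethylpent-1-ene; 1 (3R)-3-methyloxolan-2-one
Product: 6 (3R,7R)-1-hydroxy-3,7,8-trimethylnon-8-en-4-one, via alkyllithium 5 (not isolated)
Conditions: t-BuLi (2.0 equiv), Et2O/pentane, −78 °C; then 1 (0.9 equiv), −78 °C; AcOH quench at −78 °C
Reagents that add atoms: none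
Why: Lithium–iodine exchange gives a primary alkyllithium that cannot cyclise onto its alkene (only a four-membered ring is possible), and single acyl addition to the lactone as in step 1 gives the hydroxy ketone with both stereocentres carried over from 4 and 1.

Step 5
Reactants: 6 (3R,7R)-1-hydroxy-3,7,8-trimethylnon-8-en-4-one
Product: 7 (3R,7R)-3,7,8-trimethyl-4-methylidenenon-8-en-1-ol
Conditions: Ph3PCH3Br (2.5 equiv), KN(SiMe3)2 (2.4 equiv), THF, 0 °C → rt
Reagents that add atoms: methyltriphenylphosphonium bromide, C[P+](c1ccccc1)(c1ccccc1)c1ccccc1.[Br-]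
Why: Wittig methylenation; any competing enolisation goes to the unhindered CH2 side of the ketone, which leaves the α-methyl stereocentre intact.

Step 6
Reactants: 7 (3R,7R)-3,7,8-trimethyl-4-methylidenenon-8-en-1-ol
Product: 8 (3R,7R)-9-iodo-2,3,7-trimethyl-6-methylidenenon-1-ene
Conditions: I2, PPh3, imidazole, CH2Cl2, 0 °C
Reagents that add atoms: iodine, [I][I]
Why: Appel-type iodination of the primary alcohol by SN2; the two 1,1-disubstituted alkenes are inert to the phosphine–iodine adduct.

**Right fragment (C14–C24)**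

Step 7
Reactants: 9 (3S)-3-methyloxolan-2-one [(S)-α-methyl-γ-butyrolactone]
Product: 10 (3S)-5-hydroxy-3-methylpentan-2-one
Conditions: MeLi (1.05 equiv), Et2O, −78 °C; AcOH quench at −78 °C
Reagents that add atoms: methyllithium, [Li]C
Why: Single acyl addition to the lactone via the stable lithium lactolate, as in step 1; the stereocentre (future C22) comes from 9.

Step 8
Reactants: 10 (3S)-5-hydroxy-3-methylpentan-2-one
Product: 11 (3S)-3,4-dimethylpent-4-en-1-ol
Conditions: Ph3PCH3Br (2.5 equiv), KN(SiMe3)2 (2.4 equiv), THF, 0 °C → rt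
Reagents that add atoms: methyltriphenylphosphonium bromide, C[P+](c1ccccc1)(c1ccccc1)c1ccccc1.[Br-]
Why: Wittig methylenation as in step 2, without epimerisation of the α-methyl centre.

Step 9
Reactants: 11 (3S)-3,4-dimethylpent-4-en-1-ol
Product: 12 (3S)-5-iodo-2,3-dimethylpent-1-ene
Conditions: I2, PPh3, imidazole, CH2Cl2, 0 °C
Reagents that add atoms: iodine, [I][I]
Why: Appel-type iodination of the primary alcohol by SN2.

Step 10
Reactants: 12 (3S)-5-iodo-2,3-dimethylpent-1-ene; 1 (3R)-3-methyloxolan-2-one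
Product: 14 (3R,7S)-1-hydroxy-3,7,8-trimethylnon-8-en-4-one, via alkyllithium 13 (not isolated)
Conditions: t-BuLi (2.0 equiv), Et2O/pentane, −78 °C; then 1 (0.9 equiv), −78 °C; AcOH quench at −78 °C
Reagents that add atoms: none
Why: Lithium–iodine exchange then single acyl addition to the (R)-lactone as in step 4; C22 (S) comes from 12 and C18 (R) from 1.

Step 11
Reactants: 14 (3R,7S)-1-hydroxy-3,7,8-trimethylnon-8-en-4-one
Product: 15 (3R,7S)-3,7,8-trimethyl-4-methylidenenon-8-en-1-ol
Conditions: Ph3PCH3Br (2.5 equiv), KN(SiMe3)2 (2.4 equiv), THF, 0 °C → rt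
Reagents that add atoms: methyltriphenylphosphonium bromide, C[P+](c1ccccc1)(c1ccccc1)c1ccccc1.[Br-]
Why: Wittig methylenation as in step 5.

Step 12
Reactants: 15 (3R,7S)-3,7,8-trimethyl-4-methylidenenon-8-en-1-ol
Product: 16 (3S,7R)-9-iodo-2,3,7-trimethyl-6-methylidenenon-1-ene
Conditions: I2, PPh3, imidazole, CH2Cl2, 0 °C
Reagents that add atoms: iodine, [I][I]
Why: Appel-type iodination of the primary alcohol by SN2.

Step 13
Reactants: 16 (3S,7R)-9-iodo-2,3,7-trimethyl-6-methylidenenon-1-ene
Product: 17 (5R,9S)-5,9,10-trimethyl-6-methylideneundec-10-en-1-yne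
Conditions: LiC≡CH·H2NCH2CH2NH2 (1.5 equiv), DMSO, 15 °C → rt
Reagents that add atoms: lithium acetylide–ethylenediamine complex, [Li]C#C.NCCN
Why: SN2 alkylation of lithium acetylide by an unhindered primary iodide in a dipolar aprotic solvent; no stereocentre is touched.

Step 14
Reactants: 17 (5R,9S)-5,9,10-trimethyl-6-methylideneundec-10-en-1-yne
Product: 19 (1E,5R,9S)-1-iodo-2,5,9,10-tetramethyl-6-methylideneundeca-1,10-diene, via alkenylalane 18 (not isolated)
Conditions: Me3Al (2.5 equiv), (C5H5)2ZrCl2 (0.25 equiv), CH2Cl2, 0 °C → rt; then I2, THF, −30 → 0 °C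
Reagents that add atoms: trimethylaluminium, C[Al](C)C; iodine, [I][I]
Why: Negishi zirconium-catalysed carboalumination adds Me and Al syn across the terminal alkyne with methyl on the internal carbon, and iodinolysis with retention gives the (E)-iodide; the 1,1-disubstituted alkenes do not react under these conditions.

**Central fragment (C10–C13)**

Step 15
Reactants: 20 (3R)-3-hydroxyoxolan-2-one [(R)-α-hydroxy-γ-butyrolactone]
Product: 21 (3R)-3-(benzyloxy)oxolan-2-one
Conditions: benzyl 2,2,2-trichloroacetimidate (1.3 equiv), TfOH (cat.), CH2Cl2/cyclohexane, 0 °C → rt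
Reagents that add atoms: benzyl 2,2,2-trichloroacetimidate, N=C(OCc1ccccc1)C(Cl)(Cl)Cl
Why: Acid-catalysed O-benzylation by the trichloroacetimidate uses no base, so the enolisable α-centre (future C11) is not epimerised.

Step 16
Reactants: 21 (3R)-3-(benzyloxy)oxolan-2-one
Product: 22 (2R)-2-(benzyloxy)-4-hydroxy-N-methoxy-N-methylbutanamide
Conditions: MeNH(OMe)·HCl (3 equiv), Me3Al (3 equiv), CH2Cl2, 0 °C → rt; aq. potassium sodium tartrate (KNaC4H4O6) work-up
Reagents that add atoms: N,O-dimethylhydroxylamine hydrochloride, CNOC.Cl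
Why: Weinreb aminolysis of the lactone by the aluminium amide opens the ring at the acyl carbon only; the stereocentre is not involved.

Step 17
Reactants: 22 (2R)-2-(benzyloxy)-4-hydroxy-N-methoxy-N-methylbutanamide
Product: 23 (2R)-2-(benzyloxy)-4-iodo-N-methoxy-N-methylbutanamide
Conditions: I2, PPh3, imidazole, CH2Cl2, 0 °C; used at once
Reagents that add atoms: iodine, [I][I]
Why: Appel-type iodination of the primary alcohol; external iodide outruns the weakly nucleophilic Weinreb carbonyl oxygen at 0 °C.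

**Assembly**

Step 18
Reactants: 23 (2R)-2-(benzyloxy)-4-iodo-N-methoxy-N-methylbutanamide; 19 (1E,5R,9S)-1-iodo-2,5,9,10-tetramethyl-6-methylideneundeca-1,10-diene
Product: 25 (2R,5E,9R,13S)-2-(benzyloxy)-N-methoxy-N,6,9,13,14-pentamethyl-10-methylidenepentadeca-5,14-dienamide, via alkylzinc iodide 24 (not isolated)
Conditions: Zn dust (activated: BrCH2CH2Br, Me3SiCl), THF/DMA, 35 °C; then 19 (0.65 equiv), Pd(PPh3)4 (5 mol %), 40 °C
Reagents that add atoms: none
Why: Zinc inserts into the primary C–I bond and tolerates the Weinreb amide, and the Negishi sp3–sp2 cross-coupling on zerovalent palladium keeps the (E)-geometry of the vinyl iodide; the zinc reagent has no β-leaving group.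

Step 19
Reactants: 25 (2R,5E,9R,13S)-2-(benzyloxy)-N-methoxy-N,6,9,13,14-pentamethyl-10-methylidenepentadeca-5,14-dienamide
Product: 26 (3R,6E,10R,14S)-3-(benzyloxy)-7,10,14,15-tetramethyl-11-methylidenehexadeca-6,15-dien-2-one
Conditions: MeMgBr (3 equiv), THF, −78 → 0 °C; H2O quench
Reagents that add atoms: methylmagnesium bromide, C[Mg]Br
Why: Weinreb ketone synthesis; the chelated tetrahedral adduct survives until quench, which prevents over-addition and α-epimerisation.

Step 20
Reactants: 8 (3R,7R)-9-iodo-2,3,7-trimethyl-6-methylidenenon-1-ene; 26 (3R,6E,10R,14S)-3-(benzyloxy)-7,10,14,15-tetramethyl-11-methylidenehexadeca-6,15-dien-2-one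
Product: 29 (3R,7R,10R,11R,14E,18R,22S)-11-(benzyloxy)-2,3,7,10,15,18,22,23-octamethyl-6,19-dimethylidenetetracosa-1,14,23-trien-10-ol, via alkyllithium 27 (not isolated), via Grignard reagent 28 (not isolated)
Conditions: 8 (1.4 equiv), t-BuLi (2.8 equiv), Et2O/pentane, −78 °C; MgBr2·OEt2 (1.8 equiv), −78 → 0 °C; then 26 (1.0 equiv), THF, −78 °C; H2O quench
Reagents that add atoms: none
Why: Cram-chelate (Still) Grignard addition: magnesium bridges the carbonyl and benzyloxy oxygens and the primary alkyl group enters from the face bearing H at C11, giving the syn diol pattern, that is (10R) from (11R).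

Step 21
Reactants: 29 (3R,7R,10R,11R,14E,18R,22S)-11-(benzyloxy)-2,3,7,10,15,18,22,23-octamethyl-6,19-dimethylidenetetracosa-1,14,23-trien-10-ol
Product: 30 (3R,7R,10R,11R,14E,18R,22S)-2,3,7,10,15,18,22,23-octamethyl-6,19-dimethylidenetetracosa-1,14,23-triene-10,11-diol
Conditions: lithium 4,4'-di-tert-butylbiphenylide (4 equiv), THF, −78 °C; H2O quench
Reagents that add atoms: none
Why: Reductive debenzylation by electron transfer from the arene radical anion cleaves only the benzylic C–O bond; isolated alkenes are not reduced at −78 °C and no stereocentre is touched.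

Step 22
Reactants: 30 (3R,7R,10R,11R,14E,18R,22S)-2,3,7,10,15,18,22,23-octamethyl-6,19-dimethylidenetetracosa-1,14,23-triene-10,11-diol
Product: 31 (3R,7R,10R,11R,14E,18R,22S)-2,3,7,10,15,18,22,23-octamethyl-6,19-dimethylidene-10,11-bis(trimethylsilyloxy)tetracosa-1,14,23-triene
Conditions: N-(trimethylsilyl)imidazole (4 equiv), CH2Cl2, rt
Reagents that add atoms: N-(trimethylsilyl)imidazole, C[Si](C)(C)n1ccnc1
Why: Silyl transfer from a neutral, powerful silyl donor covers the secondary and the tertiary hydroxyl without acid or strong base.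

Step 23
Reactants: 31 (3R,7R,10R,11R,14E,18R,22S)-2,3,7,10,15,18,22,23-octamethyl-6,19-dimethylidene-10,11-bis(trimethylsilyloxy)tetracosa-1,14,23-triene; 32 all-trans-canthaxanthin (β,β-carotene-4,4'-dione)
Product: 33 target CNP0354203.2 (canthaxanthin ketalised at C-4' by diol 30; spiro carbon R)
Conditions: 32 (3 equiv), Me3SiOTf (0.1 equiv), 2,6-di-tert-butyl-4-methylpyridine (0.05 equiv), CH2Cl2, −78 → −20 °C, dark, Ar; pyridine quench; silica gel, then preparative HPLC
Reagents that add atoms: none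
Why: Noyori ketalisation: the silyl triflate activates one carbonyl, the bis-silyl ether supplies both oxygens and no water or protic acid meets the polyene, while excess diketone holds the reaction at the mono-ketal. C10 and C11 are untouched; the spiro carbon is not controlled, so it forms as a mixture of two epimers under equilibrating conditions, from which the (R)-epimer is separated by HPLC and the other is re-equilibrated with Me3SiOTf and recycled.

**Compound list**
1 | (3R)-3-methyloxolan-2-one, (R)-α-methyl-γ-butyrolactone | O=C1[C@H](C)CCO1 | starting material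
2 | (3R)-5-hydroxy-3-methylpentan-2-one | CC(=O)[C@H](C)CCO | intermediate
3 | (3R)-3,4-dimethylpent-4-en-1-ol | C=C(C)[C@H](C)CCO | intermediate
4 | (3R)-5-iodo-2,3-dimethylpent-1-ene | C=C(C)[C@H](C)CCI | intermediate
5 | [(3R)-3,4-dimethylpent-4-en-1-yl]lithium | C=C(C)[C@H](C)CC[Li] | intermediate
6 | (3R,7R)-1-hydroxy-3,7,8-trimethylnon-8-en-4-one | C=C(C)[C@H](C)CCC(=O)[C@H](C)CCO | intermediate
7 | (3R,7R)-3,7,8-trimethyl-4-methylidenenon-8-en-1-ol | C=C(C)[C@H](C)CCC(=C)[C@H](C)CCO | intermediate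
8 | (3R,7R)-9-iodo-2,3,7-trimethyl-6-methylidenenon-1-ene | C=C(C)[C@H](C)CCC(=C)[C@H](C)CCI | intermediate
9 | (3S)-3-methyloxolan-2-one, (S)-α-methyl-γ-butyrolactone | O=C1[C@@H](C)CCO1 | starting material
10 | (3S)-5-hydroxy-3-methylpentan-2-one | CC(=O)[C@@H](C)CCO | intermediate
11 | (3S)-3,4-dimethylpent-4-en-1-ol | C=C(C)[C@@H](C)CCO | intermediate
12 | (3S)-5-iodo-2,3-dimethylpent-1-ene | C=C(C)[C@@H](C)CCI | intermediate
13 | [(3S)-3,4-dimethylpent-4-en-1-yl]lithium | C=C(C)[C@@H](C)CC[Li] | intermediate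
14 | (3R,7S)-1-hydroxy-3,7,8-trimethylnon-8-en-4-one | C=C(C)[C@@H](C)CCC(=O)[C@H](C)CCO | intermediate
15 | (3R,7S)-3,7,8-trimethyl-4-methylidenenon-8-en-1-ol | C=C(C)[C@@H](C)CCC(=C)[C@H](C)CCO | intermediate
16 | (3S,7R)-9-iodo-2,3,7-trimethyl-6-methylidenenon-1-ene | C=C(C)[C@@H](C)CCC(=C)[C@H](C)CCI | intermediate
17 | (5R,9S)-5,9,10-trimethyl-6-methylideneundec-10-en-1-yne | C=C(C)[C@@H](C)CCC(=C)[C@H](C)CCC#C | intermediate
18 | dimethyl[(1E,5R,9S)-2,5,9,10-tetramethyl-6-methylideneundeca-1,10-dien-1-yl]alane | C=C(C)[C@@H](C)CCC(=C)[C@H](C)CC/C(C)=C/[Al](C)C | intermediate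
19 | (1E,5R,9S)-1-iodo-2,5,9,10-tetramethyl-6-methylideneundeca-1,10-diene | C=C(C)[C@@H](C)CCC(=C)[C@H](C)CC/C(C)=C/I | intermediate
20 | (3R)-3-hydroxyoxolan-2-one, (R)-α-hydroxy-γ-butyrolactone | O=C1OCC[C@H]1O | starting material
21 | (3R)-3-(benzyloxy)oxolan-2-one | O=C1OCC[C@H]1OCc1ccccc1 | intermediate
22 | (2R)-2-(benzyloxy)-4-hydroxy-N-methoxy-N-methylbutanamide | OCC[C@@H](OCc1ccccc1)C(=O)N(C)OC | intermediate
23 | (2R)-2-(benzyloxy)-4-iodo-N-methoxy-N-methylbutanamide | ICC[C@@H](OCc1ccccc1)C(=O)N(C)OC | intermediate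
24 | {(3R)-3-(benzyloxy)-4-[methoxy(methyl)amino]-4-oxobutyl}zinc iodide | I[Zn]CC[C@@H](OCc1ccccc1)C(=O)N(C)OC | intermediate
25 | (2R,5E,9R,13S)-2-(benzyloxy)-N-methoxy-N,6,9,13,14-pentamethyl-10-methylidenepentadeca-5,14-dienamide | C=C(C)[C@@H](C)CCC(=C)[C@H](C)CC/C(C)=C/CC[C@@H](OCc1ccccc1)C(=O)N(C)OC | intermediate
26 | (3R,6E,10R,14S)-3-(benzyloxy)-7,10,14,15-tetramethyl-11-methylidenehexadeca-6,15-dien-2-one | C=C(C)[C@@H](C)CCC(=C)[C@H](C)CC/C(C)=C/CC[C@@H](OCc1ccccc1)C(C)=O | intermediate
27 | [(3R,7R)-3,7,8-trimethyl-4-methylidenenon-8-en-1-yl]lithium | C=C(C)[C@H](C)CCC(=C)[C@H](C)CC[Li] | intermediate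
28 | [(3R,7R)-3,7,8-trimethyl-4-methylidenenon-8-en-1-yl]magnesium bromide | C=C(C)[C@H](C)CCC(=C)[C@H](C)CC[Mg]Br | intermediate
29 | (3R,7R,10R,11R,14E,18R,22S)-11-(benzyloxy)-2,3,7,10,15,18,22,23-octamethyl-6,19-dimethylidenetetracosa-1,14,23-trien-10-ol | C=C(C)[C@H](C)CCC(=C)[C@H](C)CC[C@@](C)(O)[C@H](OCc1ccccc1)CC/C=C(\C)CC[C@@H](C)C(=C)CC[C@H](C)C(=C)C | intermediate
30 | (3R,7R,10R,11R,14E,18R,22S)-2,3,7,10,15,18,22,23-octamethyl-6,19-dimethylidenetetracosa-1,14,23-triene-10,11-diol | C=C(C)[C@H](C)CCC(=C)[C@H](C)CC[C@@](C)(O)[C@H](O)CC/C=C(\C)CC[C@@H](C)C(=C)CC[C@H](C)C(=C)C | intermediate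
31 | 10,11-bis(trimethylsilyl) ether of diol 30 | C=C(C)[C@H](C)CCC(=C)[C@H](C)CC[C@@](C)(O[Si](C)(C)C)[C@H](O[Si](C)(C)C)CC/C=C(\C)CC[C@@H](C)C(=C)CC[C@H](C)C(=C)C | intermediate
32 | all-trans-canthaxanthin (β,β-carotene-4,4'-dione) | O=C1CCC(C)(C)C(/C=C/C(C)=C/C=C/C(C)=C/C=C/C=C(C)/C=C/C=C(C)/C=C/C2=C(C)C(=O)CCC2(C)C)=C1C | starting material
33 | CNP0354203.2: canthaxanthin whose C-4' is the spiro carbon (R) of a 1,3-dioxolane closed by O-10 and O-11 of diol 30 (C10 R, C11 R) | C=C(C)[C@H](C)CCC(=C)[C@H](C)CC[C@@]1(C)O[C@@]2(CCC(C)(C)C(/C=C/C(C)=C/C=C/C(C)=C/C=C/C=C(C)/C=C/C=C(C)/C=C/C3=C(C)C(=O)CCC3(C)C)=C2C)O[C@@H]1CC/C=C(\C)CC[C@@H](C)C(=C)CC[C@H](C)C(=C)C | target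

**Totals**
Total step count: 23. Longest linear sequence: 14 steps (from 9 through steps 7–14 and 18–23 to 33).

**Three steps most likely to fail**

Step 23 is the weakest point. The ketone is conjugated to the whole polyene and flanked by a methyl-bearing sp2 carbon, the diol is secondary/tertiary, the polyene is acid-sensitive, and nothing controls the spiro carbon. If the silyl-triflate condensation gives no ketal or degrades the polyene, the fallback is an acetal exchange that never uses the silyl ether. It sets out from canthaxanthin 32 and the free diol 30. Canthaxanthin 32 is treated with HC(OMe)3 and MeOH under pyridinium p-toluenesulfonate to give all-trans-4',4'-dimethoxy-β,β-caroten-4-one F1. F1 is then warmed with diol 30 and pyridinium p-toluenesulfonate in benzene at 45 °C while methanol is pumped off; the two methoxy groups are exchanged for the diol and the route is rejoined at 33 (same HPLC separation of the spiro epimers).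

Step 17 is the second risk. The activated γ-hydroxy Weinreb amide can close back to lactone 21 through its carbonyl oxygen, and iodide 23 is labile for the same reason. The fallback carries the acid as an ethyl ester through the coupling and sets out from lactone 20. Ring opening with Me3SiCl/NaI in MeCN followed by EtOH gives ethyl (2R)-2-hydroxy-4-iodobutanoate F2. Benzyl trichloroacetimidate with catalytic TfOH gives ethyl (2R)-2-(benzyloxy)-4-iodobutanoate F3. Zinc dust converts F3 into [(3R)-3-(benzyloxy)-4-ethoxy-4-oxobutyl]zinc iodide F4, which is coupled with vinyl iodide 19 under Pd(PPh3)4 to give ethyl (2R,5E,9R,13S)-2-(benzyloxy)-6,9,13,14-tetramethyl-10-methylidenepentadeca-5,14-dienoate F5. MeNH(OMe)·HCl with i-PrMgCl in THF at −20 °C turns F5 into the Weinreb amide, and the route is rejoined at 25.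

Step 4 is the third risk (step 10 runs the same chemistry). A primary alkyllithium may add twice to the lactone or deprotonate it. The fallback replaces the lactone by a Weinreb amide as the acylating partner and sets out from lactone 1 and alkyllithium 5. Lactone 1 is opened with MeNH(OMe)·HCl/Me3Al to (2R)-4-hydroxy-N-methoxy-N,2-dimethylbutanamide F6. Silylation with t-BuMe2SiCl and imidazole gives (2R)-4-[(tert-butyldimethylsilyl)oxy]-N-methoxy-N,2-dimethylbutanamide F7. Addition of alkyllithium 5 at −78 °C gives (3R,7R)-1-[(tert-butyldimethylsilyl)oxy]-3,7,8-trimethylnon-8-en-4-one F8. Desilylation with HF·pyridine in THF, which does not enolise the ketone, rejoins the route at 6.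

**Further compounds**
F1 | step 23 | all-trans-4',4'-dimethoxy-β,β-caroten-4-one | COC1(OC)CCC(C)(C)C(/C=C/C(C)=C/C=C/C(C)=C/C=C/C=C(C)/C=C/C=C(C)/C=C/C2=C(C)C(=O)CCC2(C)C)=C1C
F2 | step 17 | ethyl (2R)-2-hydroxy-4-iodobutanoate | ICC[C@@H](O)C(=O)OCC
F3 | step 17 | ethyl (2R)-2-(benzyloxy)-4-iodobutanoate | ICC[C@@H](OCc1ccccc1)C(=O)OCC
F4 | step 17 | [(3R)-3-(benzyloxy)-4-ethoxy-4-oxobutyl]zinc iodide | I[Zn]CC[C@@H](OCc1ccccc1)C(=O)OCC
F5 | step 17 | ethyl (2R,5E,9R,13S)-2-(benzyloxy)-6,9,13,14-tetramethyl-10-methylidenepentadeca-5,14-dienoate | C=C(C)[C@@H](C)CCC(=C)[C@H](C)CC/C(C)=C/CC[C@@H](OCc1ccccc1)C(=O)OCC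
F6 | step 4 | (2R)-4-hydroxy-N-methoxy-N,2-dimethylbutanamide | CON(C)C(=O)[C@H](C)CCO
F7 | step 4 | (2R)-4-[(tert-butyldimethylsilyl)oxy]-N-methoxy-N,2-dimethylbutanamide | CON(C)C(=O)[C@H](C)CCO[Si](C)(C)C(C)(C)C
F8 | step 4 | (3R,7R)-1-[(tert-butyldimethylsilyl)oxy]-3,7,8-trimethylnon-8-en-4-one | C=C(C)[C@H](C)CCC(=O)[C@H](C)CCO[Si](C)(C)C(C)(C)C
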